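## Structural features

The target is a germacranolide. A ten-membered carbocycle (C1–C10) is fused across C6–C7 to a five-membered α,β-unsaturated γ-lactone (O–C6, C7=C11, C12=O). C7 is therefore a ring-fusion atom and also one end of the tetrasubstituted butenolide alkene. Two trans trisubstituted epoxides sit on the large ring at C1–C10 and C4–C5, C11 carries an acetoxymethyl group (C13), and C8 carries an (E)-2-methylbut-2-enoate (tiglate). The six stereocentres are (1R,4R,5R,6S,8S,10R). C4, C5 and C6 are contiguous, C10 and C1 form a second pair, and C8 is separated from C6 by the sp2 atom C7. In α/β terms the oxygens at C6 and C8 are both α, the epoxides are 1β,10α and 4α,5β, and both methyl groups are β. The fragile parts are the epoxides (acid opens them, also across the ring), the C6 and C8 oxygens (both allylic and γ to the lactone carbonyl, so prone to elimination or acyl shift under base), the primary allylic acetate, and the tiglate, whose alkene must not meet OsO4. The real difficulty is a ten-membered ring that is hard to close by ordinary C–C bond formation, together with oxygenation at C6 and C8, two sp3 carbons that no small reagent can pick out among the many allylic C–H positions. The key step uses the fact that C6 is an allylic methylene between the C4=C5 alkene and C7, whose side chain ends in the C12 carboxyl. Once an enzyme puts oxygen on the α face of C6, that oxygen is placed to close the five-membered lactone onto C12.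

## Logic of the disconnections

**17 to 16.** The C7=C11 π bond is traced back to a C11–O bond and a C7–H bond (retrosynthetic addition of water). The tetrasubstituted butenolide alkene makes both neighbouring C–O bonds allylic and base-labile, so it is best made last under neutral conditions. The gain is an sp3 C11 carbinol that comes from dihydroxylation. The demand is an elimination that runs towards C7 and not towards C13, which needs H7 and the C11 oxygen on the same face and a reagent that spares epoxides and esters.

**16 to 14 and 15.** The C8–O bond is cut. The enzymatic hydroxylation delivers the 8β oxygen, while 17 needs 8α, so one SN2 esterification both inverts C8 and attaches the acyl group from 15. It is placed after the osmylation so that the alkene of 15 never meets OsO4. It is placed before the dehydration so that no free secondary hydroxyl competes with the tertiary one. The demand is SN2 displacement at a hindered secondary carbon by a weakly acidic carboxylic acid, with the tertiary C11 hydroxyl staying passive.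

**14 to 13.** The acetyl C–O bond at O13 is cut. This separates the primary hydroxyl from the secondary and tertiary ones without protecting groups. The demand is kinetic selectivity for the primary position.

**13 to 12.** The C11–O and C13–O bonds are cut, which returns the exocyclic C11=C13 alkene. One reaction oxidises C13 and places at C11 the leaving group for the later alkene shift, and in 12 this is the only alkene left. The demand is neutral conditions and addition from the α face, so that the C11 oxygen ends up cis to H7.

**12 to 10 (through 11).** The four epoxide C–O bonds are cut, returning the two E ring alkenes. Four stereocentres (C1, C10, C4, C5) are removed at once, and all of them are controlled by the ring conformation of 10, which exposes only the outer face of each alkene. The demand is a buffered oxidant that also reaches the deactivated C4=C5 alkene and leaves the conjugated methylene alone.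

**10 to 8 (through 9).** The C6–O bond and the O–C12 acyl bond are cut. This removes the lactone ring and the C6 stereocentre and leaves a monocyclic triene acid. The demand is site and face selectivity at one allylic methylene among many, which only an enzyme active site offers.

**8 to 3 (through 4, 5, 6 and 7).** The C8–O bond, the C12 oxygens and the C6–C7 ring bond (germacrane numbering) are cut. The ten-membered ring, both E alkenes and the C7 stereocentre then come from an acyclic, achiral diphosphate in one enzymatic operation. The demand is gentle handling, because the germacrene intermediates undergo Cope rearrangement on heating and cyclise in acid.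

**3 to 2 to 1.** The C1–O–P bond and then the C1–Cl bond are cut. This is the standard activation of an allylic alcohol as its diphosphate. The demand is SN2 conditions that do not scramble the 2E alkene.

## Other disconnections considered

**Alternative 1:** The cut joins C1 to C6. The ten-membered ring is treated as a bicyclo[4.4.0]dec-1(6)-ene, the octalin A1 (C7 as dimethyl ketal, C8 as silyl ether, C10 as methoxymethyl ether). The forward key step is ozonolysis with reductive work-up to the ten-membered 1,6-diketone A2.
- **In favour:** no macrocyclisation is needed, and cleavage of a tetrasubstituted ring-fusion alkene is a dependable reaction. C8 and C10 are set on a rigid six-membered ring, and C8 is already α, so no inversion is required. Everything is ordinary laboratory chemistry without protein expression. On these points it is the equal or the better of the chosen plan.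
- **Against:** A2 is far from 17 in oxidation pattern. C1 and C6 are ketones that must be told apart, and C1 must be reduced and closed with the C10 oxygen to the trans epoxide. C4 is a saturated methine, so the C4–C5 epoxide requires dehydrogenation, epoxidation and reduction at C6. The butenolide with its acetoxymethyl group must still be annulated onto C6 and C7, for example by intramolecular Horner–Wadsworth–Emmons reaction. The 1,6-dione can also undergo transannular aldol closure.
- **Comparison:** on structure, the chosen plan obtains ring, E,E-diene and both oxygens at C6 and C8 from enzymes, while A2 supplies only the ring and two of six stereocentres. On mechanism, ozonolysis is more predictable than a cell-free P450 reaction. On step economy, this route would be expected to need well over twenty steps against nine.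

**Alternative 2:** The cut removes the C8–O and C13–O bonds together. The precursor is the diepoxy 7,11(13)-diene lactone A3, whose C8=C7–C11=C13 unit is held s-cis by the lactone ring (C7=C8 is taken as Z, with C9 outside the diene). The forward key step is (4+2) addition of singlet oxygen to give the 8,13-endoperoxide A4 with the alkene moved to C7=C11.
- **In favour:** one step installs the C8 oxygen, the C13 oxygen and the butenolide alkene. The chosen plan needs steps 6, 7 and 9 for this, and there is no regiochemical question of an elimination. If the oxygen arrives on the α face, no inversion is needed. From A3 the route is cycloaddition, O–O reduction, acetylation and tigloylation with retention. That is equal to or slightly shorter than the late stage of the chosen plan, and A3 could be reached from 12 by dehydration.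
- **Against:** the diene is conjugated to the lactone carbonyl and therefore electron-poor towards singlet oxygen. Ene reactions at C6–H and C9–H can compete. The face of attack at C8 rests only on the conformation of a flexible ring. A3 is a reactive cross-conjugated diene that may dimerise or take up nucleophiles. A4 is base-sensitive at C8–H.
- **Comparison:** on structure this alternative is better matched to the C8/C13/C7=C11 triad. On mechanism its facial control is weaker than SN2 inversion of an enzymatically set centre. It still needs the ten-membered ring and the C6 oxygen from elsewhere.

**Alternative 3:** The cut removes the C5–C6 ring bond and the C4–CH3 bond. The precursor is the acyclic ynal A5, a terminal alkyne tethered to a 2-formyl alkenoate that already carries the C13 acetate and the 8α silyl ether. The forward key step is alkylative macrocyclisation with Ni(COD)2 (zerovalent nickel) and Me2Zn. Syn addition of methyl and C6 across the alkyne gives the 4E alkene, and the resulting alkoxide lactonises to A6.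
- **In favour:** it is convergent, and one step would build the ring, the trisubstituted alkene, the C6–O centre and the lactone. The butenolide, the acetate and the correct C8 configuration are carried in from simple asymmetric chemistry. Only desilylation, esterification with 15 and double epoxidation would remain, which is shorter after the key step than the chosen plan.
- **Against:** closing a strained ten-membered E,E-diene through an oxanickelacycle is a demanding case for a reaction that is best suited to larger rings, and oligomerisation or the exocyclic mode may compete. The aldehyde in A5 sits on a doubly activated alkene that can take up Me2Zn in conjugate fashion. C6 would be controlled only remotely by C8 across sp2 C7. A5 itself would need roughly a dozen steps.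
- **Comparison:** on structure this alternative is the most direct. On mechanism the ring closure and the C6 configuration are less secure than in the enzymatic step. The late double epoxidation rests on the same conformational argument in both plans, so that point is equal.

Key step: step 4

Numbering: germacrane numbering is used throughout (ring C1–C10, C11 on C7, C12 carboxyl or lactone carbonyl, C13 exocyclic carbon, C14 methyl on C10, C15 methyl on C4).

Remark (assumption): the recombinant enzymes (germacrene A synthase, germacrene A oxidase, the 8β-hydroxylase, eupatolide synthase, cytochrome P450 reductase, glucose dehydrogenase) are treated as catalysts prepared by heterologous expression, not as starting materials.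

Remark (check of the structures): the key-step acid is (7R,8R) with H7 α and the C8 hydroxyl β, and its lactone is (6R,7R,8R); no structural correction was needed. C6 changes from R in 10 to S in 17 only because the C4–C5 epoxide raises the CIP rank of C5 above C7. C8 changes from R to S by a true inversion. The order of the late steps was changed so that esterification at C8 comes after osmylation and before dehydration.

## Route

Step 1
Reactants: 1 (2E,6E)-farnesol
Product: 2 (2E,6E)-farnesyl chloride
Conditions: NCS, Me2S, CH2Cl2, −30 → 0 °C
Reagents that add atoms: N-chlorosuccinimide, O=C1CCC(=O)N1Cl
Why: Corey–Kim chlorination; the sulfonium-activated primary allylic alcohol is displaced by chloride at C1 in an SN2 reaction under nearly neutral conditions, so neither allylic transposition nor isomerisation of the 2E alkene is expected.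

Step 2
Reactants: 2 (2E,6E)-farnesyl chloride
Product: 3 (2E,6E)-farnesyl diphosphate, triammonium salt
Conditions: (Bu4N)3HP2O7, MeCN, rt; then cation-exchange resin (NH4+ form), aq NH4HCO3
Reagents that add atoms: tris(tetrabutylammonium) hydrogen diphosphate, CCCC[N+](CCCC)(CCCC)CCCC.CCCC[N+](CCCC)(CCCC)CCCC.CCCC[N+](CCCC)(CCCC)CCCC.OP(=O)([O-])OP(=O)([O-])[O-]; ammonium hydrogencarbonate, [NH4+].OC(=O)[O-]
Why: SN2 displacement of a primary allylic chloride by the diphosphate anion in a dipolar aprotic solvent, the standard preparation of prenyl diphosphates; ion exchange gives the water-soluble ammonium salt that terpene synthases accept.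

Step 3
Reactants: 3 (2E,6E)-farnesyl diphosphate, triammonium salt
Product: 8 8β-hydroxygermacra-1(10),4,11(13)-trien-12-oic acid, via germacrene A 4 (not isolated), via germacrene A alcohol 5 (not isolated), via germacrene A aldehyde 6 (not isolated), via germacrene A acid 7 (not isolated)
Conditions: germacrene A synthase, MgCl2; yeast microsomes with germacrene A oxidase (CYP71AV type), germacrene A acid 8β-hydroxylase (CYP71BL1 type) and cytochrome P450 reductase; NADPH (cat.), D-glucose, glucose dehydrogenase, air, HEPES pH 7.5, 25 °C
Reagents that add atoms: dioxygen, O=O
Why: One-pot enzyme cascade of the sunflower pathway: the class 1 terpene synthase ionises the diphosphate, closes the ten-membered ring and loses a proton to give (R)-germacrene A, with C7 set by the enzyme fold. The oxidase then oxidises the isopropenyl methyl three times to the acid, and the hydroxylase inserts oxygen into the 8β C–H bond with retention by hydrogen abstraction and oxygen rebound. The one-pot format avoids handling the volatile, Cope-labile hydrocarbon 4.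

Step 4
Reactants: 8 8β-hydroxygermacra-1(10),4,11(13)-trien-12-oic acid
Product: 10 eupatolide (8β-hydroxygermacra-1(10),4,11(13)-trien-12,6α-olide), via 6α-hydroxy acid 9 (not isolated)
Conditions: yeast microsomes with eupatolide synthase (CYP71DD6 type) and cytochrome P450 reductase, NADPH (cat.), D-glucose, glucose dehydrogenase, air, HEPES pH 7.5, 30 °C
Reagents that add atoms: dioxygen, O=O
Why: The ferryl oxo haem of the P450 (tetravalent iron, porphyrin radical cation), formed from O2 and two electrons passed on from NADPH by the reductase, abstracts the 6α hydrogen of 8, which is allylic to the C4=C5 alkene, and the carbon radical recombines at once with the iron-bound hydroxyl on the same face (oxygen rebound), giving the 6α-alcohol 9 with retention. The closest known reaction type is the allylic C–H hydroxylation of germacrene A acids by the costunolide and eupatolide synthases of the CYP71 family, of which this is the 8β-hydroxylated case. The γ-lactone then closes without further catalysis by 5-exo-trig attack of O6 on the C12 carboxyl carbon (addition–elimination with loss of water), because O6 on the α face and the acrylic acid arm on the β face of C7 are trans and within bonding distance; the 8β-hydroxyl, which would have to close a cis-fused ring, has coexisted with the acid since step 3 and is not expected to compete. The one new stereocentre, C6 (R in 10), is controlled by the enzyme pocket, which presents only the 6α hydrogen to the oxidant; the substrate has no useful bias of its own. The step needs site selectivity for C6 over the other allylic positions (C2, C3, C7, C9, C14, C15), face selectivity, and rebound at C6 and not at C4 of the allyl radical; all three come from the fixed orientation of the substrate over the haem, anchored by its carboxylate and the C8 hydroxyl. The C7 centre, both E ring alkenes and the methylene group are untouched, so 10 carries C6 as 17 requires and C8 with the configuration that step 8 inverts.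

Step 5
Reactants: 10 eupatolide
Product: 12 1β,10α:4α,5β-diepoxy-8β-hydroxygermacr-11(13)-en-12,6α-olide, via 1,10-monoepoxide 11 (not isolated)
Conditions: mCPBA (2.5 equiv), NaHCO3, CH2Cl2, 0 °C → rt
Reagents that add atoms: 3-chloroperoxybenzoic acid, OOC(=O)c1cccc(Cl)c1
Why: Prilezhaev epoxidation; the peracid should attack the outer face of each E alkene in the crown conformation with C14 and C15 both β, giving the 1β,10α and 4α,5β epoxides. The electron-rich C1=C10 alkene reacts first, the C4=C5 alkene (deactivated by the allylic lactone oxygen) second, and the conjugated methylene is too electron-poor to react; NaHCO3 keeps the acid by-product from triggering transannular cyclisation of 11.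

Step 6
Reactants: 12 1β,10α:4α,5β-diepoxy-8β-hydroxygermacr-11(13)-en-12,6α-olide
Product: 13 1β,10α:4α,5β-diepoxy-8β,11α,13-trihydroxygermacran-12,6α-olide
Conditions: OsO4 (5 mol %), NMO, acetone–H2O, rt
Reagents that add atoms: osmium tetroxide (catalytic oxygen carrier), O=[Os](=O)(=O)=O; N-methylmorpholine N-oxide, C[N+]1([O-])CCOCC1; water, O
Why: Catalytic OsO4/NMO syn dihydroxylation of the only remaining alkene; OsO4 should add to the lactone face opposite C8 and its axial 8β-hydroxyl, which is the α face on the side of H7, giving the 11α-hydroxyl cis to H7. The neutral conditions should leave both epoxides and the lactone intact.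

Step 7
Reactants: 13 1β,10α:4α,5β-diepoxy-8β,11α,13-trihydroxygermacran-12,6α-olide
Product: 14 13-acetoxy-1β,10α:4α,5β-diepoxy-8β,11α-dihydroxygermacran-12,6α-olide
Conditions: Ac2O (1.1 equiv), pyridine, CH2Cl2, 0 °C
Reagents that add atoms: acetic anhydride, CC(=O)OC(C)=O
Why: Kinetically controlled acylation; with one equivalent of anhydride and no acyl-transfer catalyst the primary C13 hydroxyl should react well before the hindered axial C8 hydroxyl and the tertiary C11 hydroxyl.

Step 8
Reactants: 14 13-acetoxy-1β,10α:4α,5β-diepoxy-8β,11α-dihydroxygermacran-12,6α-olide; 15 tiglic acid
Product: 16 13-acetoxy-1β,10α:4α,5β-diepoxy-11α-hydroxy-8α-[(E)-2-methylbut-2-enoyloxy]germacran-12,6α-olide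
Conditions: PPh3, DIAD, toluene, 0 °C → rt
Reagents that add atoms: none
Why: Mitsunobu esterification; the secondary C8 hydroxyl is activated on phosphorus and displaced by the carboxylate of 15 in an SN2 reaction, which inverts C8 from β to α and attaches the ester in one operation. The tertiary C11 hydroxyl is not activated under these conditions, and the pseudo-axial 8β leaving group is open to backside attack from the α face.

Step 9
Reactants: 16 13-acetoxy-1β,10α:4α,5β-diepoxy-11α-hydroxy-8α-[(E)-2-methylbut-2-enoyloxy]germacran-12,6α-olide
Product: 17 13-acetoxy-1β,10α:4α,5β-diepoxy-8α-[(E)-2-methylbut-2-enoyloxy]germacr-7(11)-en-12,6α-olide (target)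
Conditions: Burgess reagent, toluene, 50 °C
Reagents that add atoms: none
Why: Burgess dehydration; the tertiary alcohol is sulfonylated on oxygen and then loses the elements of water by a thermal syn elimination through a cyclic transition state. H7 is cis to the C11 oxygen and can be reached, and its loss gives the tetrasubstituted alkene conjugated to the lactone carbonyl, whereas loss of a C13 hydrogen would give a less substituted enol acetate. The neutral, aprotic conditions should spare the epoxides, the acetate and the tiglate.

## Compound list

1 | (2E,6E)-farnesol | CC(C)=CCC/C(C)=C/CC/C(C)=C/CO | starting material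
2 | (2E,6E)-farnesyl chloride | CC(C)=CCC/C(C)=C/CC/C(C)=C/CCl | intermediate
3 | (2E,6E)-farnesyl diphosphate, triammonium salt | CC(C)=CCC/C(C)=C/CC/C(C)=C/COP(=O)([O-])OP(=O)([O-])[O-].[NH4+].[NH4+].[NH4+] | intermediate
4 | (R)-germacrene A, germacra-1(10)E,4E,11(13)-triene with H7 α (formed and consumed in step 3) | C1C/C(C)=C/CC/C(C)=C/C[C@@H]1C(C)=C | intermediate
5 | germacrene A alcohol, germacra-1(10)E,4E,11(13)-trien-12-ol (formed and consumed in step 3) | C1C/C(C)=C/CC/C(C)=C/C[C@@H]1C(=C)CO | intermediate
6 | germacrene A aldehyde, germacra-1(10)E,4E,11(13)-trien-12-al (formed and consumed in step 3) | C1C/C(C)=C/CC/C(C)=C/C[C@@H]1C(=C)C=O | intermediate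
7 | germacrene A acid, germacra-1(10)E,4E,11(13)-trien-12-oic acid (formed and consumed in step 3) | C1C/C(C)=C/CC/C(C)=C/C[C@@H]1C(=C)C(=O)O | intermediate
8 | (7R,8R)-8β-hydroxygermacra-1(10)E,4E,11(13)-trien-12-oic acid (H7 α) | O[C@@H]1C/C(C)=C/CC/C(C)=C/C[C@@H]1C(=C)C(=O)O | intermediate
9 | 6α,8β-dihydroxygermacra-1(10)E,4E,11(13)-trien-12-oic acid (formed and consumed in step 4) | O[C@@H]1C/C(C)=C/CC/C(C)=C/[C@@H](O)[C@@H]1C(=C)C(=O)O | intermediate
10 | eupatolide, (6R,7R,8R)-8β-hydroxygermacra-1(10)E,4E,11(13)-trien-12,6α-olide | O[C@@H]1C/C(C)=C/CC/C(C)=C/[C@H]2OC(=O)C(=C)[C@H]12 | intermediate
11 | 1β,10α-epoxy-8β-hydroxygermacra-4E,11(13)-dien-12,6α-olide (formed and consumed in step 5) | O[C@@H]1C[C@@]2(C)O[C@@H]2CC/C(C)=C/[C@H]2OC(=O)C(=C)[C@H]12 | intermediate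
12 | 1β,10α:4α,5β-diepoxy-8β-hydroxygermacr-11(13)-en-12,6α-olide | O[C@@H]1C[C@@]2(C)O[C@@H]2CC[C@@]2(C)O[C@@H]2[C@H]2OC(=O)C(=C)[C@H]12 | intermediate
13 | 1β,10α:4α,5β-diepoxy-8β,11α,13-trihydroxygermacran-12,6α-olide (C11 hydroxyl cis to H7) | O[C@@H]1C[C@@]2(C)O[C@@H]2CC[C@@]2(C)O[C@@H]2[C@H]2OC(=O)[C@](O)(CO)[C@H]12 | intermediate
14 | 13-acetoxy-1β,10α:4α,5β-diepoxy-8β,11α-dihydroxygermacran-12,6α-olide | O[C@@H]1C[C@@]2(C)O[C@@H]2CC[C@@]2(C)O[C@@H]2[C@H]2OC(=O)[C@](O)(COC(C)=O)[C@H]12 | intermediate
15 | tiglic acid, (E)-2-methylbut-2-enoic acid | C/C=C(\C)C(=O)O | starting material
16 | 13-acetoxy-1β,10α:4α,5β-diepoxy-11α-hydroxy-8α-[(E)-2-methylbut-2-enoyloxy]germacran-12,6α-olide | C/C=C(\C)C(=O)O[C@H]1C[C@@]2(C)O[C@@H]2CC[C@@]2(C)O[C@@H]2[C@H]2OC(=O)[C@](O)(COC(C)=O)[C@H]12 | intermediate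
17 | (1R,4R,5R,6S,8S,10R)-13-acetoxy-1β,10α:4α,5β-diepoxy-8α-[(E)-2-methylbut-2-enoyloxy]germacr-7(11)-en-12,6α-olide (CNP0251711.1) | C/C=C(\C)C(=O)O[C@H]1C[C@@]2(C)O[C@@H]2CC[C@@]2(C)O[C@@H]2[C@H]2OC(=O)C(COC(C)=O)=C12 | target

## Step count and least certain steps

Total step count: 9. Longest linear sequence: 9 steps (1 to 17); 15 enters at step 8.

**Step 4 (key step).** The most likely failure is low conversion in the cell-free system. Membrane-bound P450 enzymes lose activity outside the cell, electron transfer from the reductase can become uncoupled from substrate oxidation, and the triene acid slowly undergoes Cope rearrangement during long incubations. The fallback moves the reaction into living cells. The eupatolide synthase gene is added to a Saccharomyces cerevisiae strain that already expresses germacrene A synthase, germacrene A oxidase, the 8β-hydroxylase and the reductase. The hydroxylation then takes place on 8 as it is formed in the intact membrane, with cofactor supplied by metabolism. This sets out from 8 (generated in the cell) and comes back at 10, and it makes no new compound.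

**Step 9.** The elimination may take the wrong direction, towards a C13 hydrogen, giving an enol acetate. It may also fail for lack of a syn hydrogen if the osmylation in step 6 had added from the β face, which would place the C11 oxygen trans to H7. The fallback replaces the elimination by an oxygen ene reaction and sets out from 12. Photo-oxygenation (O2, visible light, tetraphenylporphyrin, CH2Cl2, 0 °C) is a Schenck ene reaction in which singlet oxygen bonds to C13 and removes H7, the only allylic hydrogen of the methylene lactone, so the alkene can only move to C7=C11. This gives 8β-hydroxy-13-hydroperoxy-1β,10α:4α,5β-diepoxygermacr-7(11)-en-12,6α-olide F1. PPh3 reduces it to the 8β,13-diol F2. Acetylation of the primary hydroxyl (Ac2O, pyridine, 0 °C) gives the 13-acetate F3. Mitsunobu esterification of F3 with 15 (PPh3, DIAD) inverts C8 and comes back to the route at 17.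

**Step 8.** Elimination towards C7 or C9 may compete with substitution, or activation may be incomplete, because C8 is flanked by the quaternary C11 and tiglic acid is a weak acid for this reaction. The neighbouring tertiary hydroxyl could also interfere. The fallback separates activation from displacement and sets out from 14. Chloromethanesulfonyl chloride and pyridine (0 °C) convert the C8 hydroxyl into the 8β-chloromethanesulfonate F4. The caesium salt of 15 (15, Cs2CO3, 18-crown-6, toluene, 60 °C) then displaces it with inversion and comes back at 16.

**Step 3.** The cascade may stall. Germacrene A can be lost by evaporation, Cope rearrangement or acid-induced cyclisation before it is oxidised. The alcohol and aldehyde stages may accumulate if the three enzymes are not balanced. The fallback is de novo fermentation in a Saccharomyces cerevisiae strain that co-expresses the synthase, the oxidase, the 8β-hydroxylase and the reductase. It sets out from 3 as made by the cell from glucose, in place of steps 1 and 2, and comes back at 8 by extraction of the culture. It makes no new compound.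

## Further compounds

F0 | step 4 | none | none
F1 | step 9 | 8β-hydroxy-13-hydroperoxy-1β,10α:4α,5β-diepoxygermacr-7(11)-en-12,6α-olide | O[C@@H]1C[C@@]2(C)O[C@@H]2CC[C@@]2(C)O[C@@H]2[C@H]2OC(=O)C(COO)=C12
F2 | step 9 | 8β,13-dihydroxy-1β,10α:4α,5β-diepoxygermacr-7(11)-en-12,6α-olide | O[C@@H]1C[C@@]2(C)O[C@@H]2CC[C@@]2(C)O[C@@H]2[C@H]2OC(=O)C(CO)=C12
F3 | step 9 | 13-acetoxy-8β-hydroxy-1β,10α:4α,5β-diepoxygermacr-7(11)-en-12,6α-olide | O[C@@H]1C[C@@]2(C)O[C@@H]2CC[C@@]2(C)O[C@@H]2[C@H]2OC(=O)C(COC(C)=O)=C12
F4 | step 8 | 13-acetoxy-8β-(chloromethanesulfonyloxy)-1β,10α:4α,5β-diepoxy-11α-hydroxygermacran-12,6α-olide | ClCS(=O)(=O)O[C@@H]1C[C@@]2(C)O[C@@H]2CC[C@@]2(C)O[C@@H]2[C@H]2OC(=O)[C@](O)(COC(C)=O)[C@H]12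
F0 | step 3 | none | none
A1 | alternative 1 | octalin precursor: 4β-methyl-bicyclo[4.4.0]dec-1(6)-ene with C7 dimethyl ketal, 8α-tert-butyldimethylsilyloxy, 10β-methyl and 10α-methoxymethoxy groups (germacrane numbering) | C[C@H]1CCC2=C(C1)C(OC)(OC)[C@@H](O[Si](C)(C)C(C)(C)C)C[C@@]2(C)OCOC
A2 | alternative 1 | ten-membered C1,C6-diketone with C7 dimethyl ketal, C8 silyl ether and C10 methoxymethyl ether | O=C1CC[C@H](C)CC(=O)C(OC)(OC)[C@@H](O[Si](C)(C)C(C)(C)C)C[C@@]1(C)OCOC
A3 | alternative 2 | 1β,10α:4α,5β-diepoxygermacra-7Z,11(13)-dien-12,6α-olide | C=C1/C2=C/C[C@@]3(C)O[C@@H]3CC[C@@]3(C)O[C@@H]3[C@H]2OC1=O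
A4 | alternative 2 | 8α,13-epidioxy-1β,10α:4α,5β-diepoxygermacr-7(11)-en-12,6α-olide | O1OCC2=C3[C@@H]1C[C@@]1(C)O[C@@H]1CC[C@@]1(C)O[C@@H]1[C@H]3OC2=O
A5 | alternative 3 | acyclic ynal: methyl (Z)-2-(acetoxymethyl)-3-formyl-alk-2-enoate carrying the 8α-silyloxy group, the 1(10)E alkene and the terminal C4≡C5 alkyne | C#CCC/C=C(\C)C[C@H](O[Si](C)(C)C(C)(C)C)/C(C=O)=C(\COC(C)=O)C(=O)OC
A6 | alternative 3 | 13-acetoxy-8α-(tert-butyldimethylsilyloxy)germacra-1(10)E,4E,7(11)-trien-12,6α-olide | CC(C)(C)[Si](C)(C)O[C@H]1C/C(C)=C/CC/C(C)=C/[C@H]2OC(=O)C(COC(C)=O)=C12
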